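**Retrosynthetic overview**
1. Numbering: C1 CH(OAc), C2 C=O, C3=C4(CH3), C5 fusion CH, C6 CH2, C7 CH(side chain), C8 C=O, C9 CH2, C10 C(CH3), C11 carbinol C. Ring A = C1–C5 plus C10; ring B = C5–C10.
2. Feature: the quaternary fusion carbon C10 lies β to the ring B ketone C8 (through C9) and carries C1 of ring A, so it is treated as a β-keto radical. Cutting C1–C10 opens ring A to a C5 side chain C4(=CH2)–C3H2–C2(OAc)=C1H2. Drawing a C8–C10 bond contracts ring B to a 1-silyloxy-5-methylbicyclo[3.1.0]hexane with C9 as the cyclopropane CH2.
3. Late cuts: the O-acetyl at C1; C7–C11 (axial Mukaiyama aldol with methyl pyruvate); C1–O (α′-oxidation of the ring A enone, then ketol equilibration).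
4. Early cuts: enol acetate from a terminal alkyne; cyclopropane from the C8=C10 silyl enol ether; C4–C5 by asymmetric conjugate addition to 2-methylcyclopentenone, which sets C5.
5. Ring order: cyclopentane (bought), cyclopropane (step 3), then in one operation ring B by expansion and ring A by 6-endo radical closure (step 6).

Key step: step 6

Assumption: the (S,R,R) phosphoramidite in step 2 is taken to deliver the alkenyl group to the enone face that gives (R)-C5. If the sense is the opposite, the mirror-image ligand is used and nothing else changes.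

Step 1
Reactants: 1 ethynyltrimethylsilane; 2 2,3-dibromopropene
Product: 4 (4-bromopent-4-en-1-yn-1-yl)trimethylsilane, via alkynylmagnesium bromide 3 (not isolated)
Conditions: EtMgBr, THF, 0 °C to rt; then CuBr (5 mol %), 2, THF, rt to 50 °C
Reagents that add atoms: none
Why: Copper-catalysed allylic substitution by an alkynyl Grignard reagent takes only the allylic bromide (direct and allylic-shift attack give the same product), and the vinylic C–Br bond is inert under these conditions.

Step 2
Reactants: 4 (4-bromopent-4-en-1-yn-1-yl)trimethylsilane; 5 2-methylcyclopent-2-en-1-one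
Product: 8 triethyl({(3R)-2-methyl-3-[5-(trimethylsilyl)pent-1-en-4-yn-2-yl]cyclopent-1-en-1-yl}oxy)silane, via alkenyl Grignard reagent 6 (not isolated), via magnesium enolate 7 (not isolated)
Conditions: 4, Mg turnings, 2-MeTHF, 40 °C; added over 2 h to 5, CuBr·SMe2 (5 mol %), (S,R,R)-BINOL-derived N,N-bis(1-phenylethyl)phosphoramidite (6 mol %), t-BuOMe, −78 °C; then Et3SiCl, Et3N, DMPU, −78 to 0 °C
Reagents that add atoms: chlorotriethylsilane CC[Si](Cl)(CC)CC
Why: In this copper-catalysed asymmetric conjugate addition of a Grignard reagent to an α-substituted cyclopentenone the ligand on copper selects the enone face and sets C5 (R), and O-silylation of the regiodefined magnesium enolate fixes the tetrasubstituted C8=C10 enol ether.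

Step 3
Reactants: 8 triethylsilyl enol ether
Product: 9 (1S,4R,5R)-5-methyl-1-(triethylsilyloxy)-4-[5-(trimethylsilyl)pent-1-en-4-yn-2-yl]bicyclo[3.1.0]hexane
Conditions: Et2Zn (1.3 equiv), CH2I2 (1.3 equiv), Et2O–toluene, 0 °C; pyridine, aq. NaHCO3
Reagents that add atoms: diiodomethane ICI
Why: In this Simmons–Smith cyclopropanation (Furukawa variant) the electrophilic zinc carbenoid, used in slight excess only, should take the electron-rich silyl enol ether ahead of the 1,1-disubstituted alkene and approach anti to the C5 side chain, which sets C8 and C10 (both erased again in step 6).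

Step 4
Reactants: 9 silyloxycyclopropane with silylated alkyne
Product: 10 (1S,4R,5R)-5-methyl-4-(pent-1-en-4-yn-2-yl)-1-(triethylsilyloxy)bicyclo[3.1.0]hexane
Conditions: K2CO3 (0.3 equiv), MeOH–THF, 0 °C to rt
Reagents that add atoms: none
Why: Base-catalysed protiodesilylation removes the alkynyl trimethylsilyl group, and the hindered tertiary triethylsilyl ether on the cyclopropane should survive carbonate in methanol.

Step 5
Reactants: 10 terminal alkyne
Product: 11 4-[(1S,4R,5R)-5-methyl-1-(triethylsilyloxy)bicyclo[3.1.0]hexan-4-yl]penta-1,4-dien-2-yl acetate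
Conditions: AcOH (1.3 equiv), [RuCl2(p-cymene)]2 (1 mol %), tri(2-furyl)phosphine (2 mol %), Na2CO3 (4 mol %), toluene, 50 °C
Reagents that add atoms: acetic acid CC(=O)O
Why: Ruthenium-catalysed Markovnikov hydroacyloxylation of a terminal alkyne gives the 2-acetoxy-1-alkene, and this carbonate-buffered neutral catalyst is preferred to a cationic gold or silver salt with acid, which would be likely to open the donor cyclopropane.

Step 6
Reactants: 11 enol acetate silyloxycyclopropane
Product: 13 (5R,10R)-10-methyl-4-methylene-trans-decalin-2,8-dione (H5 anti to C10–CH3), via gem-chloroacetate 12 (not isolated)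
Conditions: FeCl3 (2.2 equiv, DMF solution added over 6 h), DMF (0.005 M in 11), 0 °C to rt; aq. NaHCO3
Reagents that add atoms: none
Why: Proposed new method: FeCl3 takes the silyl group off the C8 oxygen, and the resulting cyclopropoxide of trivalent iron breaks homolytically at the internal C8–C10 bond, which releases the ring strain and gives the C8 ketone together with a tertiary, non-conjugated radical at C10; this radical adds to the CH2 terminus C1 of the enol acetate, the acetoxy-stabilised C2 radical takes chlorine from a second FeCl3, and 12 loses acetyl chloride to leave the C2 ketone. The closest known reaction types are the FeCl3-mediated ring expansion of 1-silyloxybicyclo[n.1.0]alkanes, whose β-keto radicals are known to be chlorinated or to close 5-exo onto pendant alkenes, and the 6-endo closure of tertiary radicals in oxidative polyene cyclisations; what has not been shown is 6-endo capture by an enol ester. Ring B is closed by one-carbon ring expansion (cleavage of the zero bridge of the bicyclo[3.1.0]hexane, no new bond) and ring A by a 6-endo-trig radical addition that forms C1–C10. The one new stereocentre, C10, is controlled by C5: in the chair-like transition state the side chain sits equatorial on ring B and C1 bonds to the face of C10 that leaves the methyl group axial and anti to H5 (trans fusion), a course open to this radical because, unlike an enone in a polar Michael closure, it is not conjugated with C8=O and is not tied to axial attack. The step needs internal rather than external bond cleavage (secured by the tertiary radical and the six-membered ketone it gives), 6-endo rather than 5-exo closure (secured by the fully substituted C2, the sp2 C4 in the tether and the two adjacent quaternary carbons that a 5-exo closure would create) and closure ahead of chlorine transfer to C10 (helped by high dilution and slow addition of FeCl3). The homoallylic C4=CH2 group can meet the C10 radical only in a reversible 3-exo closure that returns the more stable tertiary radical on the same face, so C5 is not lost.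

Step 7
Reactants: 13 4-methylene dione
Product: 14 (5S,10R)-4,10-dimethyl-trans-decal-3-ene-2,8-dione (same spatial arrangement as 13; the C5 descriptor changes by priority only)
Conditions: DBU (0.3 equiv), CH2Cl2, rt
Reagents that add atoms: none
Why: A base-catalysed prototropic shift through the C2 dienolate moves the exocyclic alkene into conjugation as C3=C4, the thermodynamic enone, without disturbing the ring fusion under these mild conditions.

Step 8
Reactants: 14 enone dione
Product: 15 (1S,5R,10S)-1-acetoxy-4,10-dimethyl-trans-decal-3-ene-2,8-dione (axial acetate anti to C10–CH3)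
Conditions: Mn(OAc)3·2H2O (4 equiv), benzene–AcOH (10:1), reflux, Dean–Stark
Reagents that add atoms: manganese triacetate CC(=O)[O-].CC(=O)[O-].CC(=O)[O-].[Mn+3]
Why: In the Mn(OAc)3 α′-acetoxylation of enones the manganese enolate forms at the more Lewis-basic conjugated carbonyl and passes acetate to C1, its only α′ position, expected on the face anti to the C10 methyl group (axial acetate), which step 9 corrects.

Step 9
Reactants: 15 axial acetate
Product: 16 (1R,5R,10S)-1-hydroxy-4,10-dimethyl-trans-decal-3-ene-2,8-dione (equatorial OH cis to C10–CH3)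
Conditions: K2CO3 (0.5 equiv), degassed MeOH, argon, 0 °C to rt
Reagents that add atoms: none
Why: Transesterification frees the α-ketol, which should equilibrate through its enediolate to the equatorial C1 epimer that is hydrogen-bonded to C2=O, so C1 (R) is set under thermodynamic control, and short exposure under argon limits autoxidation and vinylogous isomerisation.

Step 10
Reactants: 16 equatorial ketol
Product: 17 (1R,5R,10S)-4,10-dimethyl-1,8-bis(trimethylsilyloxy)-trans-decala-3,7-dien-2-one
Conditions: Me3SiCl (5 equiv), LiN(SiMe3)2 (2.3 equiv), THF, −78 °C; Et3N, pentane, cold aq. NaHCO3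
Reagents that add atoms: chlorotrimethylsilane C[Si](C)(C)Cl
Why: In this kinetic enolisation with in situ silylation the alcohol is capped through its lithium alkoxide (which meanwhile protects the neighbouring C1–H), and the bulky amide should take the unhindered axial C7–H of the saturated ketone rather than the neopentyl C9–H or the γ-hydrogens of the enone.

Step 11
Reactants: 17 bis-silyl compound; 18 methyl pyruvate
Product: 20 methyl (2S)-2-hydroxy-2-[(1R,5R,7R,10S)-1-hydroxy-4,10-dimethyl-2,8-dioxo-trans-decal-3-en-7-yl]propanoate, via bis-silyl aldol adduct 19 (not isolated)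
Conditions: 18 (3 equiv), Cu(OTf)2 (10 mol %), (S,S)-2,2'-isopropylidenebis(4-tert-butyl-2-oxazoline) (11 mol %), CH2Cl2, −78 °C; then 1 M HCl, THF, 0 °C
Reagents that add atoms: none
Why: In this Mukaiyama aldol addition to pyruvate chelated on the bis(oxazoline) complex of divalent copper the tert-butyl groups leave only the si face of the keto group open, which sets C11 (S), and the rigid trans-decalin enol silane reacts axially at C7 on the face anti to the C10 methyl group, which sets C7 (R) with the side chain axial, after which brief cold acid removes both silyl groups without enolising C8.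

Step 12
Reactants: 20 diol
Product: 21 methyl (2S)-2-[(1R,5R,7R,10S)-1-acetoxy-4,10-dimethyl-2,8-dioxo-trans-decal-3-en-7-yl]-2-hydroxypropanoate (target CNP0211188.1)
Conditions: Ac2O (1.5 equiv), pyridine, DMAP (5 mol %), CH2Cl2, 0 °C
Reagents that add atoms: acetic anhydride CC(=O)OC(C)=O
Why: Chemoselective acylation should acetylate the secondary equatorial C1 alcohol and leave the tertiary C11 alcohol, and the weak base should not start a retro-aldol reaction or epimerise C7.

**Compound list**
1 | ethynyltrimethylsilane | C#C[Si](C)(C)C | starting material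
2 | 2,3-dibromopropene | C=C(Br)CBr | starting material
3 | [(trimethylsilyl)ethynyl]magnesium bromide | C[Si](C)(C)C#C[Mg]Br | intermediate
4 | (4-bromopent-4-en-1-yn-1-yl)trimethylsilane | C=C(Br)CC#C[Si](C)(C)C | intermediate
5 | 2-methylcyclopent-2-en-1-one | CC1=CCCC1=O | starting material
6 | [5-(trimethylsilyl)pent-1-en-4-yn-2-yl]magnesium bromide | C=C([Mg]Br)CC#C[Si](C)(C)C | intermediate
7 | bromomagnesium enolate of the (3R) conjugate adduct | C[Si](C)(C)C#CCC(=C)[C@H]1CCC(O[Mg]Br)=C1C | intermediate
8 | triethyl({(3R)-2-methyl-3-[5-(trimethylsilyl)pent-1-en-4-yn-2-yl]cyclopent-1-en-1-yl}oxy)silane | C[Si](C)(C)C#CCC(=C)[C@H]1CCC(O[Si](CC)(CC)CC)=C1C | intermediate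
9 | (1S,4R,5R)-5-methyl-1-(triethylsilyloxy)-4-[5-(trimethylsilyl)pent-1-en-4-yn-2-yl]bicyclo[3.1.0]hexane | C[Si](C)(C)C#CCC(=C)[C@H]1CC[C@]2(O[Si](CC)(CC)CC)C[C@]12C | intermediate
10 | (1S,4R,5R)-5-methyl-4-(pent-1-en-4-yn-2-yl)-1-(triethylsilyloxy)bicyclo[3.1.0]hexane | C#CCC(=C)[C@H]1CC[C@]2(O[Si](CC)(CC)CC)C[C@]12C | intermediate
11 | 4-[(1S,4R,5R)-5-methyl-1-(triethylsilyloxy)bicyclo[3.1.0]hexan-4-yl]penta-1,4-dien-2-yl acetate | C=C(OC(C)=O)CC(=C)[C@H]1CC[C@]2(O[Si](CC)(CC)CC)C[C@]12C | intermediate
12 | 2-acetoxy-2-chloro-10-methyl-4-methylene-trans-decalin-8-one (C2 undefined) | C1C[C@@H]2C(=C)CC(Cl)(OC(C)=O)C[C@@]2(C)CC1=O | intermediate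
13 | (5R,10R)-10-methyl-4-methylene-trans-decalin-2,8-dione | C1C[C@@H]2C(=C)CC(=O)C[C@@]2(C)CC1=O | intermediate
14 | (5S,10R)-4,10-dimethyl-trans-decal-3-ene-2,8-dione | C1C[C@@H]2C(C)=CC(=O)C[C@@]2(C)CC1=O | intermediate
15 | (1S,5R,10S)-1-acetoxy-4,10-dimethyl-trans-decal-3-ene-2,8-dione | C1C[C@@H]2C(C)=CC(=O)[C@@H](OC(C)=O)[C@@]2(C)CC1=O | intermediate
16 | (1R,5R,10S)-1-hydroxy-4,10-dimethyl-trans-decal-3-ene-2,8-dione | C1C[C@@H]2C(C)=CC(=O)[C@H](O)[C@@]2(C)CC1=O | intermediate
17 | (1R,5R,10S)-4,10-dimethyl-1,8-bis(trimethylsilyloxy)-trans-decala-3,7-dien-2-one | C1(=CC[C@@H]2C(C)=CC(=O)[C@H](O[Si](C)(C)C)[C@@]2(C)C1)O[Si](C)(C)C | intermediate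
18 | methyl pyruvate | COC(=O)C(C)=O | starting material
19 | bis(trimethylsilyl) ether of 20 | COC(=O)[C@@](C)(O[Si](C)(C)C)[C@H]1C[C@@H]2C(C)=CC(=O)[C@H](O[Si](C)(C)C)[C@@]2(C)CC1=O | intermediate
20 | methyl (2S)-2-hydroxy-2-[(1R,5R,7R,10S)-1-hydroxy-4,10-dimethyl-2,8-dioxo-trans-decal-3-en-7-yl]propanoate | COC(=O)[C@@](C)(O)[C@H]1C[C@@H]2C(C)=CC(=O)[C@H](O)[C@@]2(C)CC1=O | intermediate
21 | methyl (2S)-2-[(1R,5R,7R,10S)-1-acetoxy-4,10-dimethyl-2,8-dioxo-trans-decal-3-en-7-yl]-2-hydroxypropanoate | COC(=O)[C@@](C)(O)[C@H]1C[C@@H]2C(C)=CC(=O)[C@H](OC(C)=O)[C@@]2(C)CC1=O | target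

Total step count: 12. Longest linear sequence: 12 steps (from 1 or 2 to 21).

**Steps most likely to fail**

Step 6. Chlorine-atom transfer from FeCl3 to the tertiary C10 radical may outrun the slow 6-endo closure, so that ring expansion takes place without ring A being formed.
- The fallback sets out from 11 and comes back at 13. It separates ring expansion from ring closure.
- 11 is treated with excess FeCl3 in DMF at ordinary concentration, the known chlorinative ring expansion, to give the tertiary β-chloro ketone F1.
- The same C10 radical is then regenerated under reductive chain conditions ((Me3Si)3SiH and AIBN by syringe pump, benzene, 80 °C, high dilution). Here the only competing atom donor is kept scarce.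
- The cyclised C2 radical is capped by hydrogen to give the ring-closed C2 acetate F2.
- Methanolysis (K2CO3, MeOH) gives the C2 alcohol F3, and oxidation with Dess–Martin periodinane returns to 13.

Step 2. Facial discrimination by the copper catalyst may be poor for this branched alkenyl nucleophile, and uncatalysed addition may compete, so that C5 is formed with insufficient enantiomeric purity.
- The fallback sets out from 4 and comes back at 7 (and so at 8). It replaces catalyst control by a covalently bound sulfoxide auxiliary.
- Grignard reagent 6, made from 4 as before, is added at −78 °C in THF to the ZnBr2 chelate of (R)-2-(p-tolylsulfinyl)cyclopent-2-en-1-one F4. F4 is available from 2-bromocyclopent-2-enone ethylene ketal and menthyl p-toluenesulfinate.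
- In the chelate the p-tolyl group blocks one enone face, and addition gives the β-keto sulfoxide adduct F5.
- C-methylation (NaH, MeI, THF) anti to the side chain gives the methylated β-keto sulfoxide F6.
- Sulfoxide–magnesium exchange with i-PrMgBr (THF, −78 °C) releases the regiodefined enolate 7, which is silylated to 8 as in step 2.

Step 8. Oxidation may take place at the ring B ketone (C7 or C9) instead of the neopentyl C1, or conversion at C1 may be low.
- The fallback sets out from 14 and comes back at 16. It masks C8 so that a base-mediated hydroxylation has only one site.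
- Selective ketalisation of the saturated ketone (ethylene glycol, PPTS, benzene, reflux) gives the C8 ethylene ketal F7.
- Kinetic deprotonation at C1 (LDA, THF, −78 °C) and oxidation of the enolate with 2-(phenylsulfonyl)-3-phenyloxaziridine gives the axial ketol ketal F8.
- K2CO3 in MeOH equilibrates it to the equatorial ketol ketal F9, and 1 M HCl in THF removes the ketal to give 16.

**Further compounds**
F1 | step 6 | 4-[(1R)-2-chloro-2-methyl-4-oxocyclohexyl]penta-1,4-dien-2-yl acetate (C10 undefined) | C=C(OC(C)=O)CC(=C)[C@H]1CCC(=O)CC1(C)Cl
F2 | step 6 | 2-acetoxy-10-methyl-4-methylene-trans-decalin-8-one (C2 undefined) | C1C[C@@H]2C(=C)CC(OC(C)=O)C[C@@]2(C)CC1=O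
F3 | step 6 | 2-hydroxy-10-methyl-4-methylene-trans-decalin-8-one (C2 undefined) | C1C[C@@H]2C(=C)CC(O)C[C@@]2(C)CC1=O
F4 | step 2 | (R)-2-(p-tolylsulfinyl)cyclopent-2-en-1-one | Cc1ccc(cc1)[S@@](=O)C2=CCCC2=O
F5 | step 2 | (3R)-2-(p-tolylsulfinyl)-3-[5-(trimethylsilyl)pent-1-en-4-yn-2-yl]cyclopentan-1-one (C2 undefined) | C[Si](C)(C)C#CCC(=C)[C@H]1CCC(=O)C1[S@](=O)c1ccc(C)cc1
F6 | step 2 | 2-methyl-2-(p-tolylsulfinyl)-3-[5-(trimethylsilyl)pent-1-en-4-yn-2-yl]cyclopentan-1-one (methyl anti to the side chain) | C[Si](C)(C)C#CCC(=C)[C@H]1CCC(=O)[C@@]1(C)[S@](=O)c1ccc(C)cc1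
F7 | step 8 | C8 ethylene ketal of 14 | C1C[C@@H]2C(C)=CC(=O)C[C@@]2(C)CC13OCCO3
F8 | step 8 | C8 ethylene ketal of the axial C1 ketol | C1C[C@@H]2C(C)=CC(=O)[C@@H](O)[C@@]2(C)CC13OCCO3
F9 | step 8 | C8 ethylene ketal of 16 | C1C[C@@H]2C(C)=CC(=O)[C@H](O)[C@@]2(C)CC13OCCO3
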